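**Minutes of the meeting on the flask**

| flask | substrate | reagent in the second phase | remark | time | volume of the second phase over the first |
|---|---|---|---|---|---|
| teal | 28 mM (fed, over 25 h) | 22 mM | run made earlier |  |  |
| ochre | 44 mM (fed, over 25 h) | 22 mM | run made earlier |  |  |
| grey | 20 mM (fed, over 25 h) | 44 mM | run made earlier |  |  |
| flask | 20 mM (fed, over 25 h) | 22.0 mM |  | 15 d | 1.0 |

| run | time / d | target / % | substrate / % |
|---|---|---|---|
| teal | 0.333 | 4 | 26 |
| teal | 0.833 | 11 | 54 |
| teal | 1.67 | 9 | 55 |
| teal | 4.00 | 8 | 47 |
| teal | 8.00 | 0 | 50 |
| teal | 20.0 | 0 | 48 |
| ochre | 0.333 | 4 | 28 |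
| ochre | 0.833 | 12 | 63 |
| ochre | 1.67 | 12 | 68 |
| ochre | 4.00 | 6 | 62 |
| ochre | 8.00 | 0 | 63 |
| ochre | 20.0 | 0 | 62 |
| grey | 0.333 | 5 | 25 |
| grey | 0.833 | 21 | 41 |
| grey | 2.50 | 19 | 18 |
| grey | 6.00 | 2 | 8 |
| grey | 20.0 | 0 | 8 |

(scatter of a reading: 2 percentage points)

- when, up to 15 d, the flask holds most target
- the amount of target, in percent of the substrate charged, at that time
- earliest time at which at least nineteen twentieths of that best amount are there, in d
- latest time at which they still are, in d

- charges count per volume of the first phase; a concentration in a rate is the amount of a species over the volume of its own phase; every rate counts per litre of the first phase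
- the earlier runs hold the two phases in the same ratio of volumes as the flask asked about
- a reading or a percentage of target counts all its forms, free or not
- percentages count the whole charge, also what has not yet gone in

The meeting began with target, which does not stay: at 20.0 d teal and ochre read 0 % and 0 %, while their substrate holds at 48 % and 62 % of its charge. The first chemist argued that a peak is a passing share of what gets through, and that what gets through can be counted by hand.

Teal and ochre charge less reagent than substrate, so there reagent is the limiting reagent. She took the substrate consumed by the last reading, per reagent charged, and found 0.662 for teal and 0.760 for ochre. The line through these two, carried to the flask's 20 mM, gives 0.613, the reagent yield, an extrapolation that carries the scatter of the readings.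

On paper the flask's 22.0 mM of reagent covers its substrate, but this yield passes 67.4 % of the charge. Teal's highest target reading was 0.212 of what got through, and ochre's was 0.316. She therefore committed to a best between 14.3 % and 21.3 %.

The forecast's author answered that “Peak target percent barely depends on substrate charge”, and put 13 % (range 10.5 % to 16 %) at 1.4 d, with the window from 1.05 d to 2 d. Her band starts above that figure, so the two differ. Her count has no clock, so the meeting took the forecast's times.

The flask gives 17.4 % at 1.35 d, more than forecast, and stays within the asked margin of it from 1.09 d to 1.76 d.

    reagent in the reaction phase ⇌ reagent in the second phase, rate k1*([reagent in the reaction phase] - [reagent in the second phase]/K1) per volume of the first phase (partition coefficient = 0.640, kL = 1.80 × 10⁻⁴ s⁻¹)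
    substrate + reagent in the reaction phase ⇌ target (K = 54.0 L mol⁻¹, k = 0.00130 L mol⁻¹ s⁻¹)
    target ⇌ product in the second phase, rate k3*([target] - [product in the second phase]/K3) per volume of the first phase (partition coefficient = 1.80, kL = 2.30 × 10⁻⁵ s⁻¹)
    target → decomposed product (k = 3.30 × 10⁻⁵ s⁻¹)
    reagent in the reaction phase → decomposed reagent (k = 4.30 × 10⁻⁶ s⁻¹)

Of that best, 9.51 % stands as product in the second phase. At 15.0 d the flask keeps 35 % of its substrate, a reagent yield of 0.591 against the reckoned 0.613. For the same flask with 80 mM of substrate, ochre's yield of 0.760 leaves 79.1 %, and that flask holds 77 %.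

(The numbers in the tables were computed for substances that don't exist.)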